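The readings are simulated for substances that don't exist; scatter was added.

**The leftover.** Count starting material and product in a late reading and something is left over, 41.6% of the charge in the ochre run at 90.0 min and 38.0% in the blue run at 120 min. Call it reactive form and its ratio to starting material is 1.33 in ochre and 1.21 in blue, so it does not hold from one of these runs to the other. The second way supposes that each protic impurity turns one starting material into quenched substrate, and subtracts that share first, 10.0% in ochre and 6.82% in blue. The ratios become 1.01 and 0.993, and the green run gives 28.6% against 28.6% of starting material, level within the scatter of 0.3 percentage points. I therefore trust the second way, whose ochre and blue ratios lie closer together than those of the first.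

| setting | ochre | green | blue | flask |
|---|---|---|---|---|
| starting material | 1.5 M | 1.5 M | 2.2 M | 1.5 M |
| coupling partner | 0.75 M | 1.1 M | 1.5 M | 1.50 M |
| protic impurity | 0.15 M | 0.15 M | 0.15 M | 0.150 M |
| remark | run made earlier | run made earlier | run made earlier |  |
| time |  |  |  | 2.0 h |

| run | time / min | starting material / % | product / % |
|---|---|---|---|
| ochre | 30.0 | 31.6 | 26.9 |
| ochre | 60.0 | 31.5 | 27.2 |
| ochre | 90.0 | 31.3 | 27.1 |
| ochre | 120 | 31.3 | 26.6 |
| green | 15.0 | 30.8 | 29.5 |
| green | 40.0 | 28.7 | 32.6 |
| green | 80.0 | 29.0 | 32.7 |
| green | 120 | 28.6 | 32.8 |
| blue | 10.0 | 34.4 | 26.5 |
| blue | 20.0 | 32.1 | 29.9 |
| blue | 50.0 | 31.9 | 30.4 |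
| blue | 120 | 31.4 | 30.6 |

(each reading ± 0.3 percentage points)

- the reaction counts as stopped when no species that holds the starting material changes by six tenths of a point or more over the second half of the time

* why nothing more happens at 2.0 h, or that something still does (forward and back rates have come level / all of the starting material has reacted / it is still moving / the coupling partner has run out first)
* share of the starting material used up at 2.0 h
* product at 2.0 h, in percent of the starting material charged
* reactive form at 2.0 h, in percent of the starting material charged

**The forecast.** “Taking the reactive form as the mass-balance remainder”, the forecast says forward and back rates have come level, with conversion 73.4%, product 37.8% and reactive form 35.6%.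

**The even split.** My rule starts from the free pool, the charge less the impurity's share, which is 90.0% in this flask; what product does not take of it divides evenly between starting material and reactive form. I have no product figure of my own, so I borrow the forecast's, and the split gives reactive form 26.1%, my number rather than the forecast's, and conversion 73.9%.

**The flask.** In this flask, the coupling partner has run out first: the coupling partner, the limiting reagent, has 0% of its charge left at 2.00 h. Conversion is 73.7%, product 37.3% and reactive form 26.3%, which is 9.3 points below the forecast.

    starting material ⇌ reactive form (K = 1.00, k = 0.00530 /s)
    coupling partner + reactive form → product (k = 0.00460 /M/s)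
    starting material + protic impurity → quenched substrate (k = 0.0750 /M/s)
    2 coupling partner → homo dimer (k = 0.00230 /M/s)

The pool less this product, halved, gives 26.4%. A neighbouring flask charged with 0.38 M of protic impurity has a pool of 74.7%, and its product of 34.3% leaves 20.2% for each side of the split. At its end that neighbouring flask holds 20.2% of starting material and 20.2% of reactive form.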